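**Retrosynthetic overview**
- The target (numbered as a germacra-1(10),11(13)-dien-8,12-olide) comes from a C6 alcohol of opposite configuration by Mitsunobu acylation with inversion, followed by release of the 2,4-diol.
- Ten-membered ring: the C6–C7 bond (the farnesyl C1–C10 bond of germacrene biosynthesis) is closed by intramolecular SE2′ allylation of a C6 aldehyde by a C13 allylchromium held in the preformed 8,12-butenolide. This step creates the C11=C13 exo-methylene and sets C6 and C7.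
- Butenolide: O8–C12 esterification with 2-(bromomethyl)acrylic acid, then C7=C11 ring-closing metathesis.
- C8–C9: Brown (Z)-γ-aryloxyallylboration of a (Z)-enal. The enal comes from (R)-mevalonolactone (C2–C6, C15), a propargyl ether (C1, C10, C14) and DMF (C9) by acetylide acylation, Noyori transfer hydrogenation, Red-Al/I2 and formylation.
- Ring order: 8,12-lactone (butenolide) first, ten-membered carbocycle second. The side-chain acid is made from crotonaldehyde in three steps.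

Assumption: the compound is numbered as an 8,12-germacranolide (lactone O on C8, acyloxy on C6, tertiary carbinol C4, CH2OAc = C14); the given SMILES then reads (1(10)Z,2R,4S,6R,7R,8S,9S).

**Step 1**
Reactants: 1 (R)-mevalonolactone; 2 tert-butyldimethyl(prop-2-yn-1-yloxy)silane
Product: 4 (6R)-1-[(tert-butyldimethylsilyl)oxy]-6,8-dihydroxy-6-methyloct-2-yn-4-one, via the lithium acetylide 3 (not isolated)
Conditions: 2 (2.3 equiv), n-BuLi (2.2 equiv), THF, −78 °C; add 1, −78 °C, 1 h; aq NH4Cl at −78 °C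
Reagents that add atoms: none
Why: Acyl substitution of a lactone by a lithium acetylide: the lithium hemiketal is stable at −78 °C, so only one acetylide adds and cold protonation releases the hydroxy ynone; the first equivalent only deprotonates the tertiary OH, and the stereocentre of 1 is untouched.

**Step 2**
Reactants: 4 (6R)-1-[(tert-butyldimethylsilyl)oxy]-6,8-dihydroxy-6-methyloct-2-yn-4-one
Product: 6 (6R)-1-[(tert-butyldimethylsilyl)oxy]-6-hydroxy-8,8-dimethoxy-6-methyloct-2-yn-4-one, via the aldehyde 5 (not isolated)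
Conditions: PhI(OAc)2 (1.1 equiv), TEMPO (10 mol %), CH2Cl2, rt; concentrate; HC(OMe)3 (3 equiv), PPTS (5 mol %), MeOH, 0 °C
Reagents that add atoms: trimethyl orthoformate – COC(OC)OC
Why: TEMPO/PhI(OAc)2 oxidation touches only the primary alcohol, and the aliphatic aldehyde is acetalised far faster than the conjugated ynone (chemoselective oxidation, then acetalisation), so C6 is masked before any other hydroxyl exists.

**Step 3**
Reactants: 6 (6R)-1-[(tert-butyldimethylsilyl)oxy]-6-hydroxy-8,8-dimethoxy-6-methyloct-2-yn-4-one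
Product: 7 (4R,6S)-1-[(tert-butyldimethylsilyl)oxy]-8,8-dimethoxy-6-methyloct-2-yne-4,6-diol
Conditions: Ru[(R,R)-TsDPEN](p-cymene) (2 mol %), i-PrOH, rt
Reagents that add atoms: none
Why: Noyori asymmetric transfer hydrogenation of an α,β-acetylenic ketone under base-free conditions; the (R,R)-catalyst sets the propargylic carbinol (germacrane C2) as R by catalyst control, which is more reliable than 1,3-induction from a tertiary carbinol.

**Step 4**
Reactants: 7 (4R,6S)-1-[(tert-butyldimethylsilyl)oxy]-8,8-dimethoxy-6-methyloct-2-yne-4,6-diol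
Product: 9 (2Z,4R,6S)-1-[(tert-butyldimethylsilyl)oxy]-2-iodo-8,8-dimethoxy-6-methyloct-2-ene-4,6-diol, via the cyclic vinylalanate 8 (not isolated)
Conditions: Red-Al (4 equiv), THF, 0 °C → rt; EtOAc; I2, −78 → −20 °C; Rochelle salt
Reagents that add atoms: iodine – II
Why: Hydroxyl-directed trans-hydroalumination of the propargylic alcohol puts H on C3 and Al on C2 in a five-membered alanate, and iodinolysis with retention gives the (Z)-iodoalkene with iodine cis to the carbinol carbon, which fixes the later 1(10)-Z geometry.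

**Step 5**
Reactants: 9 (2Z,4R,6S)-1-[(tert-butyldimethylsilyl)oxy]-2-iodo-8,8-dimethoxy-6-methyloct-2-ene-4,6-diol
Product: 10 (4S,6R)-2,2-di-tert-butyl-6-[(1Z)-3-[(tert-butyldimethylsilyl)oxy]-2-iodoprop-1-en-1-yl]-4-(2,2-dimethoxyethyl)-4-methyl-1,3,2-dioxasilinane
Conditions: t-Bu2Si(OTf)2 (1.1 equiv), 2,6-lutidine (3 equiv), CH2Cl2, 0 °C
Reagents that add atoms: di-tert-butylsilyl bis(trifluoromethanesulfonate) – CC(C)(C)[Si](OS(=O)(=O)C(F)(F)F)(OS(=O)(=O)C(F)(F)F)C(C)(C)C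
Why: Silylene formation across the syn-1,3-diol protects the tertiary and the allylic hydroxyl in one operation; the group survives organolithiums, CAN, mild acid and Cr(II) and is removed by fluoride at the end.

**Step 6**
Reactants: 10 (4S,6R)-2,2-di-tert-butyl-6-[(1Z)-3-[(tert-butyldimethylsilyl)oxy]-2-iodoprop-1-en-1-yl]-4-(2,2-dimethoxyethyl)-4-methyl-1,3,2-dioxasilinane
Product: 12 (2Z)-2-{[(tert-butyldimethylsilyl)oxy]methyl}-3-[(4R,6S)-2,2-di-tert-butyl-6-(2,2-dimethoxyethyl)-6-methyl-1,3,2-dioxasilinan-4-yl]prop-2-enal, via the vinyllithium 11 (not isolated)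
Conditions: t-BuLi (2.1 equiv), Et2O, −78 °C, 20 min; DMF (5 equiv), −78 → −20 °C; aq NH4Cl
Reagents that add atoms: N,N-dimethylformamide – CN(C)C=O
Why: Iodine–lithium exchange proceeds with retention of alkene geometry and formylation of the vinyllithium (Bouveault-type) gives the (Z)-enal with the formyl carbon (C9) cis to C2; it is kept cold and used directly to avoid Z→E isomerisation.

**Step 7**
Reactants: 12 (2Z)-2-{[(tert-butyldimethylsilyl)oxy]methyl}-3-[(4R,6S)-2,2-di-tert-butyl-6-(2,2-dimethoxyethyl)-6-methyl-1,3,2-dioxasilinan-4-yl]prop-2-enal; 13 allyl 4-methoxyphenyl ether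
Product: 15 (3S,4S,5Z)-5-{[(tert-butyldimethylsilyl)oxy]methyl}-6-[(4R,6S)-2,2-di-tert-butyl-6-(2,2-dimethoxyethyl)-6-methyl-1,3,2-dioxasilinan-4-yl]-3-(4-methoxyphenoxy)hexa-1,5-dien-4-ol, via the allylborane 14 (not isolated)
Conditions: 13 (2.0 equiv), s-BuLi (1.9 equiv), THF, −78 °C; (+)-Ipc2BOMe (1.9 equiv); BF3·OEt2 (2.2 equiv); 12, −78 °C, 4 h; NaOH, H2O2, 0 °C → rt
Reagents that add atoms: none
Why: Brown γ-alkoxyallylboration: the (Z)-γ-aryloxyallylborane reacts through a chair transition state to give the syn 1,2-diol monoether, and the (+)-Ipc2B reagent (from (−)-α-pinene) selects the aldehyde face that gives 9S and 8S by reagent control.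

**Step 8**
Reactants: 15 (3S,4S,5Z)-5-{[(tert-butyldimethylsilyl)oxy]methyl}-6-[(4R,6S)-2,2-di-tert-butyl-6-(2,2-dimethoxyethyl)-6-methyl-1,3,2-dioxasilinan-4-yl]-3-(4-methoxyphenoxy)hexa-1,5-dien-4-ol
Product: 16 (3S,4S,5Z)-6-[(4R,6S)-2,2-di-tert-butyl-6-(2,2-dimethoxyethyl)-6-methyl-1,3,2-dioxasilinan-4-yl]-5-(hydroxymethyl)-3-(4-methoxyphenoxy)hexa-1,5-dien-4-ol
Conditions: CSA (10 mol %), MeOH/CH2Cl2, 0 °C
Reagents that add atoms: none
Why: Acid-catalysed methanolysis removes the primary allylic TBS ether, while the silylene and aryl ether are stable and the dimethyl acetal only exchanges with methanol.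

**Step 9**
Reactants: 16 (3S,4S,5Z)-6-[(4R,6S)-2,2-di-tert-butyl-6-(2,2-dimethoxyethyl)-6-methyl-1,3,2-dioxasilinan-4-yl]-5-(hydroxymethyl)-3-(4-methoxyphenoxy)hexa-1,5-dien-4-ol
Product: 17 (3S,4S,5Z)-5-(acetoxymethyl)-6-[(4R,6S)-2,2-di-tert-butyl-6-(2,2-dimethoxyethyl)-6-methyl-1,3,2-dioxasilinan-4-yl]-3-(4-methoxyphenoxy)hexa-1,5-dien-4-yl acetate
Conditions: Ac2O (4 equiv), pyridine, DMAP (10 mol %), CH2Cl2, 0 °C → rt
Reagents that add atoms: acetic anhydride – CC(=O)OC(C)=O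
Why: Standard acetylation installs the C14 and C9 acetates of the target in one step on the only two free hydroxyls.

**Step 10**
Reactants: 17 (3S,4S,5Z)-5-(acetoxymethyl)-6-[(4R,6S)-2,2-di-tert-butyl-6-(2,2-dimethoxyethyl)-6-methyl-1,3,2-dioxasilinan-4-yl]-3-(4-methoxyphenoxy)hexa-1,5-dien-4-yl acetate
Product: 18 (3S,4S,5Z)-5-(acetoxymethyl)-6-[(4R,6S)-2,2-di-tert-butyl-6-methyl-6-(2-oxoethyl)-1,3,2-dioxasilinan-4-yl]-3-hydroxyhexa-1,5-dien-4-yl acetate
Conditions: CAN (3 equiv), MeCN/H2O (4:1), 0 °C, 30 min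
Reagents that add atoms: water – O
Why: CAN oxidative dearylation of the 4-methoxyphenyl ether frees O8 without breaking the C8–O bond (retention), and the acidic aqueous medium hydrolyses the dimethyl acetal to the C6 aldehyde in the same operation; acetates and silylene survive and no base is present to move the C9 acetate.

**Step 11**
Reactants: 18 (3S,4S,5Z)-5-(acetoxymethyl)-6-[(4R,6S)-2,2-di-tert-butyl-6-methyl-6-(2-oxoethyl)-1,3,2-dioxasilinan-4-yl]-3-hydroxyhexa-1,5-dien-4-yl acetate; 19 2-(bromomethyl)prop-2-enoic acid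
Product: 20 (3S,4S,5Z)-4-acetoxy-5-(acetoxymethyl)-6-[(4R,6S)-2,2-di-tert-butyl-6-methyl-6-(2-oxoethyl)-1,3,2-dioxasilinan-4-yl]hexa-1,5-dien-3-yl 2-(bromomethyl)prop-2-enoate
Conditions: 19 (1.5 equiv), DCC (1.6 equiv), DMAP (5 mol %), CH2Cl2, −10 → 0 °C
Reagents that add atoms: none
Why: Steglich esterification of the only free hydroxyl forms the O8–C12 bond of the lactone; low temperature and low DMAP loading limit SN2′ attack on the allylic bromide and 9→8 acetyl migration.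

**Step 12**
Reactants: 20 (3S,4S,5Z)-4-acetoxy-5-(acetoxymethyl)-6-[(4R,6S)-2,2-di-tert-butyl-6-methyl-6-(2-oxoethyl)-1,3,2-dioxasilinan-4-yl]hexa-1,5-dien-3-yl 2-(bromomethyl)prop-2-enoate
Product: 21 (1S,2Z)-2-(acetoxymethyl)-1-[(2S)-4-(bromomethyl)-5-oxo-2,5-dihydrofuran-2-yl]-3-[(4R,6S)-2,2-di-tert-butyl-6-methyl-6-(2-oxoethyl)-1,3,2-dioxasilinan-4-yl]prop-2-en-1-yl acetate
Conditions: Hoveyda–Grubbs II (10 mol %), toluene (5 mM), 80 °C, Ar sparge
Reagents that add atoms: none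
Why: Ring-closing metathesis between the C7 vinyl group and the 2-substituted acrylate closes the butenolide (C7=C11) with loss of ethene; the hindered trisubstituted C1(10) alkene does not take part.

**Step 13**
Reactants: 21 (1S,2Z)-2-(acetoxymethyl)-1-[(2S)-4-(bromomethyl)-5-oxo-2,5-dihydrofuran-2-yl]-3-[(4R,6S)-2,2-di-tert-butyl-6-methyl-6-(2-oxoethyl)-1,3,2-dioxasilinan-4-yl]prop-2-en-1-yl acetate
Product: 23 (1(10)Z,2R,4R,6S,7R,8S,9S)-9,14-diacetoxy-2,4-[(di-tert-butylsilanediyl)dioxy]-6-hydroxygermacra-1(10),11(13)-dien-8,12-olide, via the allylchromium 22 (not isolated)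
Conditions: CrCl2 (8 equiv), THF, rt; 21 added over 12 h (final 1 mM); aq NH4Cl
Reagents that add atoms: none
Why: Proposed new method: Cr(II) inserts into the allylic C–Br bond and the γ-oxygenated allylchromium(III) adds through C7 to the tethered C6 aldehyde in a chair Zimmerman–Traxler transition state, forming the ten-membered ring and the C11=C13 exo-methylene; C7 is attacked anti to the C8 side chain (trans-lactone, 7R) and the ring-locked E-allylchromium (C8 trans to CH2Cr) gives the 6,7-anti (6S) alcohol, the C6 epimer that step 17 inverts; the closest known chemistry is the intramolecular Nozaki–Hiyama–Kishi allylation used to close ten-membered germacranolide rings and the intermolecular Cr- or Zn-mediated aldehyde allylation with 3-(bromomethyl)furan-2(5H)-ones.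

**Step 14**
Reactants: 24 (E)-but-2-enal
Product: 25 (Z)-2-iodobut-2-enal
Conditions: I2 (1.5 equiv), K2CO3 (1.2 equiv), DMAP (20 mol %), THF/H2O (1:1), rt
Reagents that add atoms: iodine – II
Why: α-Iodination of an enal by Baylis–Hillman-type conjugate addition of DMAP, enolate iodination and elimination; the methyl group stays trans to the formyl group, so iodine ends up cis to methyl.

**Step 15**
Reactants: 25 (Z)-2-iodobut-2-enal
Product: 26 (Z)-2-iodobut-2-en-1-ol
Conditions: NaBH4, CeCl3·7H2O, MeOH, 0 °C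
Reagents that add atoms: none
Why: Luche 1,2-reduction of the enal leaves the vinyl iodide and its geometry intact.

**Step 16**
Reactants: 26 (Z)-2-iodobut-2-en-1-ol
Product: 29 (Z)-2-(acetoxymethyl)but-2-enoic acid, via the dilithio alkoxide 27 (not isolated), via the dilithium carboxylate 28 (not isolated)
Conditions: n-BuLi (1.0 equiv), Et2O, −78 °C; t-BuLi (2.1 equiv), −78 °C; CO2; AcCl (1.05 equiv), −78 → 0 °C; 1 M HCl
Reagents that add atoms: carbon dioxide – O=C=O; acetyl chloride – CC(=O)Cl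
Why: Iodine–lithium exchange with retention followed by carboxylation puts the carboxyl group cis to the methyl group (angelate-type Z geometry), and the lithium alkoxide is acetylated by AcCl much faster than the lithium carboxylate.

**Step 17**
Reactants: 23 (1(10)Z,2R,4R,6S,7R,8S,9S)-9,14-diacetoxy-2,4-[(di-tert-butylsilanediyl)dioxy]-6-hydroxygermacra-1(10),11(13)-dien-8,12-olide; 29 (Z)-2-(acetoxymethyl)but-2-enoic acid
Product: 30 (1(10)Z,2R,4R,6R,7R,8S,9S)-6-{[(2Z)-2-(acetoxymethyl)but-2-enoyl]oxy}-9,14-diacetoxy-2,4-[(di-tert-butylsilanediyl)dioxy]germacra-1(10),11(13)-dien-8,12-olide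
Conditions: 29 (3 equiv), PPh3 (3 equiv), DIAD (3 equiv), toluene, 0 °C → rt
Reagents that add atoms: none
Why: Mitsunobu esterification: the carboxylate displaces the C6 oxyphosphonium by SN2, which installs the side chain and inverts C6 from S to R in one step; C6 is not allylic, so SN2′ is not possible, and the Z geometry of the acid is retained.

**Step 18**
Reactants: 30 (1(10)Z,2R,4R,6R,7R,8S,9S)-6-{[(2Z)-2-(acetoxymethyl)but-2-enoyl]oxy}-9,14-diacetoxy-2,4-[(di-tert-butylsilanediyl)dioxy]germacra-1(10),11(13)-dien-8,12-olide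
Product: 31 (1(10)Z,2R,4S,6R,7R,8S,9S)-6-{[(2Z)-2-(acetoxymethyl)but-2-enoyl]oxy}-9,14-diacetoxy-2,4-dihydroxygermacra-1(10),11(13)-dien-8,12-olide (CNP0126757.1)
Conditions: HF·pyridine, pyridine/THF, 0 °C → rt
Reagents that add atoms: none
Why: Fluoride cleavage of the di-tert-butylsilylene frees the C2 and C4 hydroxyls; the buffered conditions leave the three acetates, the Z-enoate and the α-methylene lactone intact and touch no stereocentre.

**Compound list**
1 | (R)-mevalonolactone, (4R)-4-hydroxy-4-methyloxan-2-one | C[C@@]1(O)CCOC(=O)C1 | starting material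
2 | tert-butyldimethyl(prop-2-yn-1-yloxy)silane | C#CCO[Si](C)(C)C(C)(C)C | starting material
3 | lithium 3-[(tert-butyldimethylsilyl)oxy]prop-1-yn-1-ide | [Li]C#CCO[Si](C)(C)C(C)(C)C | intermediate
4 | (6R)-1-[(tert-butyldimethylsilyl)oxy]-6,8-dihydroxy-6-methyloct-2-yn-4-one | OCC[C@@](C)(O)CC(=O)C#CCO[Si](C)(C)C(C)(C)C | intermediate
5 | (3R)-8-[(tert-butyldimethylsilyl)oxy]-3-hydroxy-3-methyl-5-oxooct-6-ynal | O=CC[C@@](C)(O)CC(=O)C#CCO[Si](C)(C)C(C)(C)C | intermediate
6 | (6R)-1-[(tert-butyldimethylsilyl)oxy]-6-hydroxy-8,8-dimethoxy-6-methyloct-2-yn-4-one | COC(OC)C[C@@](C)(O)CC(=O)C#CCO[Si](C)(C)C(C)(C)C | intermediate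
7 | (4R,6S)-1-[(tert-butyldimethylsilyl)oxy]-8,8-dimethoxy-6-methyloct-2-yne-4,6-diol | COC(OC)C[C@@](C)(O)C[C@@H](O)C#CCO[Si](C)(C)C(C)(C)C | intermediate
8 | sodium cyclic vinylalanate of 7 (O–Al–C2 five-membered ring, two 2-methoxyethoxy ligands; tertiary OH drawn free) | [Na+].COC(OC)C[C@@](C)(O)C[C@H]1O[Al-](OCCOC)(OCCOC)C(CO[Si](C)(C)C(C)(C)C)=C1 | intermediate
9 | (2Z,4R,6S)-1-[(tert-butyldimethylsilyl)oxy]-2-iodo-8,8-dimethoxy-6-methyloct-2-ene-4,6-diol | COC(OC)C[C@@](C)(O)C[C@@H](O)/C=C(/CO[Si](C)(C)C(C)(C)C)I | intermediate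
10 | (4S,6R)-2,2-di-tert-butyl-6-[(1Z)-3-[(tert-butyldimethylsilyl)oxy]-2-iodoprop-1-en-1-yl]-4-(2,2-dimethoxyethyl)-4-methyl-1,3,2-dioxasilinane | COC(OC)C[C@]1(C)C[C@H](/C=C(/CO[Si](C)(C)C(C)(C)C)I)O[Si](C(C)(C)C)(C(C)(C)C)O1 | intermediate
11 | vinyllithium from 10 (Li in place of I, geometry retained) | COC(OC)C[C@]1(C)C[C@H](/C=C(/CO[Si](C)(C)C(C)(C)C)[Li])O[Si](C(C)(C)C)(C(C)(C)C)O1 | intermediate
12 | (2Z)-2-{[(tert-butyldimethylsilyl)oxy]methyl}-3-[(4R,6S)-2,2-di-tert-butyl-6-(2,2-dimethoxyethyl)-6-methyl-1,3,2-dioxasilinan-4-yl]prop-2-enal | COC(OC)C[C@]1(C)C[C@H](/C=C(/CO[Si](C)(C)C(C)(C)C)C=O)O[Si](C(C)(C)C)(C(C)(C)C)O1 | intermediate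
13 | allyl 4-methoxyphenyl ether, 1-methoxy-4-(prop-2-en-1-yloxy)benzene | C=CCOc1ccc(OC)cc1 | starting material
14 | [(Z)-3-(4-methoxyphenoxy)prop-2-en-1-yl]diisopinocampheylborane (Ipc groups from (+)-Ipc2BOMe) | COc1ccc(O/C=C\CB([C@H]2C[C@H]3C[C@@H]([C@@H]2C)C3(C)C)[C@H]4C[C@H]5C[C@@H]([C@@H]4C)C5(C)C)cc1 | intermediate
15 | (3S,4S,5Z)-5-{[(tert-butyldimethylsilyl)oxy]methyl}-6-[(4R,6S)-2,2-di-tert-butyl-6-(2,2-dimethoxyethyl)-6-methyl-1,3,2-dioxasilinan-4-yl]-3-(4-methoxyphenoxy)hexa-1,5-dien-4-ol | COC(OC)C[C@]1(C)C[C@H](/C=C(/CO[Si](C)(C)C(C)(C)C)[C@H](O)[C@@H](Oc2ccc(OC)cc2)C=C)O[Si](C(C)(C)C)(C(C)(C)C)O1 | intermediate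
16 | (3S,4S,5Z)-6-[(4R,6S)-2,2-di-tert-butyl-6-(2,2-dimethoxyethyl)-6-methyl-1,3,2-dioxasilinan-4-yl]-5-(hydroxymethyl)-3-(4-methoxyphenoxy)hexa-1,5-dien-4-ol | COC(OC)C[C@]1(C)C[C@H](/C=C(/CO)[C@H](O)[C@@H](Oc2ccc(OC)cc2)C=C)O[Si](C(C)(C)C)(C(C)(C)C)O1 | intermediate
17 | (3S,4S,5Z)-5-(acetoxymethyl)-6-[(4R,6S)-2,2-di-tert-butyl-6-(2,2-dimethoxyethyl)-6-methyl-1,3,2-dioxasilinan-4-yl]-3-(4-methoxyphenoxy)hexa-1,5-dien-4-yl acetate | COC(OC)C[C@]1(C)C[C@H](/C=C(/COC(C)=O)[C@H](OC(C)=O)[C@@H](Oc2ccc(OC)cc2)C=C)O[Si](C(C)(C)C)(C(C)(C)C)O1 | intermediate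
18 | (3S,4S,5Z)-5-(acetoxymethyl)-6-[(4R,6S)-2,2-di-tert-butyl-6-methyl-6-(2-oxoethyl)-1,3,2-dioxasilinan-4-yl]-3-hydroxyhexa-1,5-dien-4-yl acetate | O=CC[C@]1(C)C[C@H](/C=C(/COC(C)=O)[C@H](OC(C)=O)[C@@H](O)C=C)O[Si](C(C)(C)C)(C(C)(C)C)O1 | intermediate
19 | 2-(bromomethyl)prop-2-enoic acid | C=C(CBr)C(=O)O | starting material
20 | (3S,4S,5Z)-4-acetoxy-5-(acetoxymethyl)-6-[(4R,6S)-2,2-di-tert-butyl-6-methyl-6-(2-oxoethyl)-1,3,2-dioxasilinan-4-yl]hexa-1,5-dien-3-yl 2-(bromomethyl)prop-2-enoate | O=CC[C@]1(C)C[C@H](/C=C(/COC(C)=O)[C@H](OC(C)=O)[C@@H](OC(=O)C(=C)CBr)C=C)O[Si](C(C)(C)C)(C(C)(C)C)O1 | intermediate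
21 | (1S,2Z)-2-(acetoxymethyl)-1-[(2S)-4-(bromomethyl)-5-oxo-2,5-dihydrofuran-2-yl]-3-[(4R,6S)-2,2-di-tert-butyl-6-methyl-6-(2-oxoethyl)-1,3,2-dioxasilinan-4-yl]prop-2-en-1-yl acetate | O=CC[C@]1(C)C[C@H](/C=C(/COC(C)=O)[C@H](OC(C)=O)[C@H]2OC(=O)C(CBr)=C2)O[Si](C(C)(C)C)(C(C)(C)C)O1 | intermediate
22 | allylchromium(III) dichloride from 21 (CrCl2 in place of Br) | O=CC[C@]1(C)C[C@H](/C=C(/COC(C)=O)[C@H](OC(C)=O)[C@H]2OC(=O)C(C[Cr](Cl)Cl)=C2)O[Si](C(C)(C)C)(C(C)(C)C)O1 | intermediate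
23 | (1(10)Z,2R,4R,6S,7R,8S,9S)-9,14-diacetoxy-2,4-[(di-tert-butylsilanediyl)dioxy]-6-hydroxygermacra-1(10),11(13)-dien-8,12-olide | C=C1C(=O)O[C@H]2[C@H]1[C@@H](O)C[C@]3(C)C[C@@H](O[Si](C(C)(C)C)(C(C)(C)C)O3)/C=C(/COC(C)=O)[C@@H]2OC(C)=O | intermediate
24 | (E)-but-2-enal (crotonaldehyde) | C/C=C/C=O | starting material
25 | (Z)-2-iodobut-2-enal | C/C=C(\I)C=O | intermediate
26 | (Z)-2-iodobut-2-en-1-ol | C/C=C(\I)CO | intermediate
27 | lithium (E)-2-lithiobut-2-en-1-olate | C/C=C(\[Li])CO[Li] | intermediate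
28 | dilithium (Z)-2-(oxidomethyl)but-2-enoate | C/C=C(\C(=O)O[Li])CO[Li] | intermediate
29 | (Z)-2-(acetoxymethyl)but-2-enoic acid | C/C=C(\C(=O)O)COC(C)=O | intermediate
30 | (1(10)Z,2R,4R,6R,7R,8S,9S)-6-{[(2Z)-2-(acetoxymethyl)but-2-enoyl]oxy}-9,14-diacetoxy-2,4-[(di-tert-butylsilanediyl)dioxy]germacra-1(10),11(13)-dien-8,12-olide | C=C1C(=O)O[C@H]2[C@H]1[C@H](OC(=O)/C(=C\C)COC(C)=O)C[C@]3(C)C[C@@H](O[Si](C(C)(C)C)(C(C)(C)C)O3)/C=C(/COC(C)=O)[C@@H]2OC(C)=O | intermediate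
31 | (1(10)Z,2R,4S,6R,7R,8S,9S)-6-{[(2Z)-2-(acetoxymethyl)but-2-enoyl]oxy}-9,14-diacetoxy-2,4-dihydroxygermacra-1(10),11(13)-dien-8,12-olide | C=C1C(=O)O[C@H]2[C@H]1[C@H](OC(=O)/C(=C\C)COC(C)=O)C[C@@](C)(O)C[C@@H](O)/C=C(/COC(C)=O)[C@@H]2OC(C)=O | target

**Step count**
Total: 18 steps. Longest linear sequence: 15 steps (steps 1–13, 17, 18); the side-chain acid takes steps 14–16.

**Steps most likely to fail, with fallbacks**

Step 13 (macrocyclisation). The allylchromium may be protonated or dimerise, or the lactone C8–O bond may open, before the ten-membered ring closes. The fallback closes the same C6–C7 bond through an allylsilane instead of an allyl-metal. It sets out from 18, which is esterified (DCC, 5 mol % DMAP) with 2-[(trimethylsilyl)methyl]prop-2-enoic acid to give the silylmethyl acrylate ester F1. Ring-closing metathesis then gives the 3-(trimethylsilylmethyl)butenolide aldehyde F2. BF3·OEt2 (CH2Cl2, −78 °C, 1 mM) triggers an intramolecular Hosomi–Sakurai reaction through an open transition state, which is expected to give the 6,7-syn alcohol, the 6R epimer of 23 F3. Yamaguchi esterification of F3 with 29 (2,4,6-trichlorobenzoyl chloride, Et3N, then DMAP, toluene; retention) brings the material back to the route at 30. If the 6S epimer forms instead, it is 23 itself.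

Step 17 (Mitsunobu at a hindered ring carbinol). Elimination towards C5 or phosphine-induced Z→E isomerisation of the acid may compete. The fallback separates activation from displacement. It sets out from 23, which is converted (Tf2O, pyridine, CH2Cl2, −40 °C) into the C6 triflate of 23 F4. The triflate is displaced with inversion by the caesium salt of 29 (Cs2CO3, 18-crown-6, toluene, 0 °C → rt), and the route is rejoined at 30.

Step 12 (metathesis onto a 2-substituted acrylate that carries an allylic bromide next to a branched carbinol). The fallback closes the lactone by lactonisation instead. It sets out from 17: OsO4 (2 mol %)/NaIO4/2,6-lutidine in dioxane–water cleaves only the terminal vinyl group to give the C7 aldehyde F5. A Morita–Baylis–Hillman reaction with methyl acrylate (DABCO, MeOH) gives the C7 carbinol adduct F6 as a mixture of C7 epimers, which does not matter later. CAN in MeCN/H2O removes the aryl ether, the freed O8 lactonises onto the methyl ester, and the acetal is hydrolysed, giving the α-methylene-β-hydroxy-γ-butyrolactone aldehyde F7. SN2′ bromination (NBS/Me2S, CH2Cl2, −20 °C) moves the alkene into the ring and returns the route at 21.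

**Further compounds**
F1 | step 13 | (3S,4S,5Z)-4-acetoxy-5-(acetoxymethyl)-6-[(4R,6S)-2,2-di-tert-butyl-6-methyl-6-(2-oxoethyl)-1,3,2-dioxasilinan-4-yl]hexa-1,5-dien-3-yl 2-[(trimethylsilyl)methyl]prop-2-enoate | O=CC[C@]1(C)C[C@H](/C=C(/COC(C)=O)[C@H](OC(C)=O)[C@@H](OC(=O)C(=C)C[Si](C)(C)C)C=C)O[Si](C(C)(C)C)(C(C)(C)C)O1
F2 | step 13 | analogue of 21 with CH2SiMe3 in place of CH2Br | O=CC[C@]1(C)C[C@H](/C=C(/COC(C)=O)[C@H](OC(C)=O)[C@H]2OC(=O)C(C[Si](C)(C)C)=C2)O[Si](C(C)(C)C)(C(C)(C)C)O1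
F3 | step 13 | (6R)-epimer of 23 | C=C1C(=O)O[C@H]2[C@H]1[C@H](O)C[C@]3(C)C[C@@H](O[Si](C(C)(C)C)(C(C)(C)C)O3)/C=C(/COC(C)=O)[C@@H]2OC(C)=O
F4 | step 17 | 6-O-trifluoromethanesulfonate of 23 (configuration unchanged) | C=C1C(=O)O[C@H]2[C@H]1[C@@H](OS(=O)(=O)C(F)(F)F)C[C@]3(C)C[C@@H](O[Si](C(C)(C)C)(C(C)(C)C)O3)/C=C(/COC(C)=O)[C@@H]2OC(C)=O
F5 | step 12 | aldehyde from 17 with CHO in place of the vinyl group | COC(OC)C[C@]1(C)C[C@H](/C=C(/COC(C)=O)[C@H](OC(C)=O)[C@@H](Oc2ccc(OC)cc2)C=O)O[Si](C(C)(C)C)(C(C)(C)C)O1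
F6 | step 12 | Morita–Baylis–Hillman adduct of F5 with methyl acrylate (both C7 epimers) | COC(OC)C[C@]1(C)C[C@H](/C=C(/COC(C)=O)[C@H](OC(C)=O)[C@@H](Oc2ccc(OC)cc2)C(O)C(=C)C(=O)OC)O[Si](C(C)(C)C)(C(C)(C)C)O1
F7 | step 12 | α-methylene-β-hydroxy-γ-butyrolactone aldehyde (both C7 epimers) | O=CC[C@]1(C)C[C@H](/C=C(/COC(C)=O)[C@H](OC(C)=O)[C@H]2OC(=O)C(=C)C2O)O[Si](C(C)(C)C)(C(C)(C)C)O1
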